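**Plan**

1. Ring numbering: C1 carries the acrylate, C2 is the vinylic CH, C3 bears CO2H, C4 the aryl group, C5 and C6 one CO2H each. The C5 carboxyl is γ,δ-unsaturated through C6 to the C1=C2 double bond. That is the footprint of a Claisen rearrangement in which C5–C6 is the new bond and C2 once carried the carboxyl oxygen.
2. Cuts: the acrylate C=C (olefination of a core aldehyde with a danshensu phosphonoacetate); then C5–C6, with C2 reconnected to the C5 carboxyl oxygen (a 6-alkenyl δ-lactone); then C2–C3 (aldol of a 3-arylglutaric acid derivative with a 3-formylbut-2-enoate); then the glutaric anhydride.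
3. Forward: arylglutaric anhydride, half-ester, oxazolidinone aldol, δ-lactone (first ring), Ireland–Claisen ring contraction to the cyclohexene (second ring), aldehyde release, olefination with the danshensu fragment, global deallylation.
4. Stereochemistry: C4 from alkaloid-catalysed methanolysis of the anhydride; C3 and C2 from the auxiliary-controlled syn aldol; C5 and C6 by transfer from C2 and from the alkene geometry (set by syn-carbocupration); the side-chain centre from (R)-danshensu.
5. Protection: every phenol and acid ends as an allyl ether or ester and all are freed together by zerovalent palladium; C3 is carried as the free acid through the rearrangement so that only the lactone can be enolised.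

Key step: step 11

Assumption: (DHQD)2AQN is taken to deliver the (S)-half-ester 7 in step 4; should its sense of induction be the opposite, the pseudo-enantiomeric (DHQ)2AQN gives 7 with no other change.

**Route**

Step 1
Reactants: 1 3,4-dihydroxybenzaldehyde
Product: 2 3,4-bis(allyloxy)benzaldehyde
Conditions: CH2=CHCH2Br, K2CO3, DMF, 60 °C
Reagents that add atoms: allyl bromide, C=CCBr
Why: Williamson etherification of both phenols under carbonate leaves the aldehyde untouched, and the allyl ethers should survive every later step until zerovalent palladium removes them.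

Step 2
Reactants: 2 3,4-bis(allyloxy)benzaldehyde; 3 ethyl acetoacetate
Product: 5 3-[3,4-bis(allyloxy)phenyl]pentanedioic acid, via bis(acetoacetate) adduct 4 (not isolated)
Conditions: piperidine (cat.), EtOH, rt; then NaOH (aq), EtOH, reflux; then HCl
Reagents that add atoms: sodium hydroxide, [Na+].[OH-]
Why: Knoevenagel condensation followed by Michael addition of a second acetoacetate gives the bis-adduct, and hot hydroxide then removes both acetyl groups by retro-Claisen cleavage and saponifies the esters, the classical entry to 3-arylglutaric acids.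

Step 3
Reactants: 5 3-[3,4-bis(allyloxy)phenyl]pentanedioic acid
Product: 6 4-[3,4-bis(allyloxy)phenyl]oxane-2,6-dione
Conditions: Ac2O, 90 °C
Reagents that add atoms: none
Why: Cyclodehydration through the mixed acetic anhydride closes the unstrained six-membered anhydride and makes the two carbonyl groups enantiotopic.

Step 4
Reactants: 6 4-[3,4-bis(allyloxy)phenyl]oxane-2,6-dione
Product: 7 (3S)-3-[3,4-bis(allyloxy)phenyl]-5-methoxy-5-oxopentanoic acid
Conditions: (DHQD)2AQN (0.3 equiv), MeOH (10 equiv), Et2O, −40 °C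
Reagents that add atoms: methanol, CO
Why: Cinchona alkaloid-catalysed (general-base) methanolysis of a prochiral cyclic anhydride opens one enantiotopic carbonyl and so fixes C4, a desymmetrisation established for 3-substituted glutaric anhydrides.

Step 5
Reactants: 7 (3S)-3-[3,4-bis(allyloxy)phenyl]-5-methoxy-5-oxopentanoic acid; 8 (4S)-4-benzyl-1,3-oxazolidin-2-one
Product: 10 methyl (3S)-3-[3,4-bis(allyloxy)phenyl]-5-[(4S)-4-benzyl-2-oxo-1,3-oxazolidin-3-yl]-5-oxopentanoate, via pivalic mixed anhydride 9 (not isolated)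
Conditions: tBuCOCl, Et3N, THF, −20 °C; then 8, LiCl, rt
Reagents that add atoms: none
Why: The acid is activated as its pivalic mixed anhydride, which N-acylates the oxazolidinone at the less hindered carbonyl (LiCl-assisted imide formation) while the methyl ester stays inert; any minor enantiomer of 7 becomes a separable diastereomer here.

Step 6
Reactants: 11 3,3-diethoxyprop-1-yne
Product: 13 tert-butyl 4,4-diethoxybut-2-ynoate, via lithium acetylide 12 (not isolated)
Conditions: n-BuLi, THF, −78 °C; Boc2O, −78 to 0 °C; aq. NH4Cl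
Reagents that add atoms: di-tert-butyl dicarbonate, CC(C)(C)OC(=O)OC(=O)OC(C)(C)C
Why: Alkoxycarbonylation of a lithium acetylide with Boc2O gives the tert-butyl ynoate, the acetal being base-stable; the tert-butyl ester is chosen because it survives ozone and falls later with acid.

Step 7
Reactants: 13 tert-butyl 4,4-diethoxybut-2-ynoate
Product: 15 tert-butyl (2Z)-3-(diethoxymethyl)penta-2,4-dienoate (vinyl trans to the ester), via alkenylcopper adduct 14 (not isolated)
Conditions: CH2=CHMgBr, CuBr·SMe2, THF, −78 °C; AcOH, −78 °C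
Reagents that add atoms: vinylmagnesium bromide, C=C[Mg]Br
Why: Carbocupration of an ynoate at −78 °C is a syn addition, so vinyl and copper end cis and, after protonation with retention, the vinyl group lies trans to the ester and the acetal cis to it.

Step 8
Reactants: 15 tert-butyl (2Z)-3-(diethoxymethyl)penta-2,4-dienoate
Product: 17 tert-butyl (2Z)-3-(diethoxymethyl)-4-oxobut-2-enoate (formyl trans to the ester), via ozonide 16 (not isolated)
Conditions: O3 (1 equiv, indicator dye), CH2Cl2, −78 °C; Me2S, −78 °C to rt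
Reagents that add atoms: ozone, [O-][O+]=O
Why: Ozonolysis (Criegee mechanism, reductive work-up) should attack the monosubstituted vinyl group far faster than the ester-deactivated trisubstituted alkene, as in the cleavage of sorbate esters to 4-oxobut-2-enoates, and leaves the alkene geometry untouched.

Step 9
Reactants: 10 methyl (3S)-3-[3,4-bis(allyloxy)phenyl]-5-[(4S)-4-benzyl-2-oxo-1,3-oxazolidin-3-yl]-5-oxopentanoate; 17 tert-butyl (2Z)-3-(diethoxymethyl)-4-oxobut-2-enoate
Product: 20 1-tert-butyl 8-methyl (2Z,4S,5S,6R)-6-[3,4-bis(allyloxy)phenyl]-5-{[(4S)-4-benzyl-2-oxo-1,3-oxazolidin-3-yl]carbonyl}-3-(diethoxymethyl)-4-hydroxyoct-2-enedioate, via boron enolate 18 (not isolated), via boron aldolate 19 (not isolated)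
Conditions: Bu2BOTf, iPr2NEt, CH2Cl2, −78 to 0 °C; 17, −78 to 0 °C; pH 7 buffer, MeOH, H2O2, 0 °C
Reagents that add atoms: none
Why: Evans syn aldol: soft enolisation gives the (Z)-boron enolate, which adds to the aldehyde through a closed Zimmerman–Traxler chair on the face dictated by the (4S)-benzyl group, setting C3 and C2 (both S) independently of the remote C4 centre.

Step 10
Reactants: 20 the syn aldol adduct
Product: 22 (2S,3S,4R)-4-[3,4-bis(allyloxy)phenyl]-2-[(1Z)-3-tert-butoxy-1-(diethoxymethyl)-3-oxoprop-1-en-1-yl]-6-oxooxane-3-carboxylic acid, via hydroxy acid 21 (not isolated)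
Conditions: LiOH, H2O2, THF/H2O, 0 °C; Na2SO3; HCl to pH 3; then PPTS (cat.), toluene, 5 Å sieves, 50 °C
Reagents that add atoms: hydrogen peroxide, OO
Why: Lithium hydroperoxide cleaves the imide at the exocyclic carbonyl without touching the α-centre, and acid catalysis then closes the only unstrained ring available, the δ-lactone between the C2 hydroxyl and the methyl ester arm; the 2,3-syn aldol and 3,4-anti relationships place alkenyl, carboxyl and aryl groups all equatorial.

Step 11
Reactants: 22 the all-equatorial 6-alkenyl δ-lactone acid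
Product: 26 (3R,4S,5R,6R)-4-[3,4-bis(allyloxy)phenyl]-6-(tert-butoxycarbonyl)-1-(diethoxymethyl)cyclohex-1-ene-3,5-dicarboxylic acid (numbering of the plan; 3,4-trans, 4,5-trans, 5,6-cis), via dipotassium enolate carboxylate 23 (not isolated), via silyl ketene acetal 24 (not isolated), via bis(trimethylsilyl) ester 25 (not isolated)
Conditions: KN(SiMe3)2 (2.2 equiv), THF, −78 °C; Me3SiCl, Et3N, −78 °C to rt; toluene, 110 °C; then H2O/MeOH, pH 5
Reagents that add atoms: none
Why: KN(SiMe3)2 first removes the C3 carboxylic acid proton and then a proton of the lactone methylene (the future C5), Me3SiCl turns the dianion into the silyl ester/O-silyl ketene acetal 24, and heating drives a concerted suprafacial [3,3] sigmatropic shift of the C5=C(OSi)–O–C2–C1=C6 array that forms C5–C6, breaks C2–O and moves the alkene to C1=C2. The closest known reaction is the Ireland–Claisen rearrangement of silyl ketene acetals of 6-alkenyl δ-lactones to cyclohex-3-enecarboxylic acids. The cyclohexene C1–C6 closes by ring contraction and not by exo or endo attack of a free chain: the C3–C4 tether forces a boat transition state shaped like a 2-oxabicyclo[2.2.2]octene, and the carbocycle is what remains when its C2–O bridge opens. C5 is set because C6 can reach only the face of the ketene acetal that carries the alkenyl group, which places the new carboxyl trans to the aryl group that was cis to that alkenyl group; C6 is set by the alkene geometry, the ester trans to C2 ending cis to the C5 carboxyl, so both centres are relayed from C2 while C3 and C4 are spectators. The step needs enolisation at the lactone methylene only and a single transition-state geometry: the first is secured because a C3 carboxylate, unlike an ester there, cannot be enolised by the amide base and so cannot trigger β-elimination of the lactone oxygen, the second because the ring excludes the chair.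

Step 12
Reactants: 26 the cyclohexene diacid
Product: 27 (3R,4S,5R,6R)-4-[3,4-bis(allyloxy)phenyl]-1-formylcyclohex-1-ene-3,5,6-tricarboxylic acid
Conditions: CF3CO2H/H2O (9:1), CH2Cl2, 0 °C to rt
Reagents that add atoms: water, O
Why: Aqueous trifluoroacetic acid hydrolyses the acetal to the conjugated aldehyde and cleaves the tert-butyl ester by the E1 (isobutene) pathway in one operation, water trapping the cation and the allyl ethers being acid-stable; no hydroxymethyl group is ever set free next to the C6 carboxyl.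

Step 13
Reactants: 27 the triacid aldehyde
Product: 28 triallyl (3R,4S,5R,6R)-4-[3,4-bis(allyloxy)phenyl]-1-formylcyclohex-1-ene-3,5,6-tricarboxylate
Conditions: CH2=CHCH2Br, KHCO3, DMF, rt
Reagents that add atoms: allyl bromide, C=CCBr
Why: Carboxylate O-alkylation with allyl bromide under hydrogencarbonate esterifies the three acids with a base too weak to move the C1=C2 double bond or to epimerise C3 or C6.

Step 14
Reactants: 29 (R)-3-(3,4-dihydroxyphenyl)lactic acid (danshensu)
Product: 30 allyl (2R)-3-[3,4-bis(allyloxy)phenyl]-2-hydroxypropanoate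
Conditions: CH2=CHCH2Br, K2CO3, DMF, rt, under N2
Reagents that add atoms: allyl bromide, C=CCBr
Why: Under K2CO3 only the carboxylate and the two phenoxides are alkylated (carboxylate alkylation and Williamson etherification); the secondary alcohol stays free and the stereocentre is not touched.

Step 15
Reactants: 30 allyl (2R)-3-[3,4-bis(allyloxy)phenyl]-2-hydroxypropanoate; 31 diethylphosphonoacetic acid
Product: 32 allyl (2R)-3-[3,4-bis(allyloxy)phenyl]-2-{[(diethoxyphosphoryl)acetyl]oxy}propanoate
Conditions: DCC, DMAP (cat.), CH2Cl2, 0 °C to rt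
Reagents that add atoms: none
Why: Steglich esterification (carbodiimide activation with DMAP catalysis) acylates the secondary alcohol under conditions that should not epimerise the α-acyloxy ester.

Step 16
Reactants: 28 the triallyl ester aldehyde; 32 the danshensu phosphonoacetate
Product: 33 octaallyl derivative of the target (four aryl allyl ethers, four allyl esters)
Conditions: LiCl, iPr2NEt, MeCN, rt
Reagents that add atoms: none
Why: Horner–Wadsworth–Emmons olefination under Masamune–Roush conditions (LiCl and an amine base) converts the enal into the (E)-dienoate and joins the two halves without a strong base.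

Step 17
Reactants: 33 the octaallyl derivative
Product: 34 the target, (2R)-2-{[(2E)-3-[(3R,4S,5R,6R)-3,5,6-tricarboxy-4-(3,4-dihydroxyphenyl)cyclohex-1-en-1-yl]prop-2-enoyl]oxy}-3-(3,4-dihydroxyphenyl)propanoic acid (ring numbering of the plan)
Conditions: Pd(PPh3)4 (cat.), morpholine, THF, rt; dilute HCl on work-up
Reagents that add atoms: none
Why: Zerovalent palladium ionises all eight allyl–oxygen bonds (Tsuji–Trost deallylation) and morpholine traps the allyl fragments, freeing four phenols and four acids at room temperature without endangering the ester linkage, the alkenes or the stereocentres.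

**Compound list**

1 | 3,4-dihydroxybenzaldehyde | O=Cc1ccc(O)c(O)c1 | starting material
2 | 3,4-bis(allyloxy)benzaldehyde | O=Cc1ccc(OCC=C)c(OCC=C)c1 | intermediate
3 | ethyl acetoacetate | CCOC(=O)CC(C)=O | starting material
4 | diethyl 2,4-diacetyl-3-[3,4-bis(allyloxy)phenyl]pentanedioate (diastereomer mixture, not isolated) | CCOC(=O)C(C(C)=O)C(c1ccc(OCC=C)c(OCC=C)c1)C(C(C)=O)C(=O)OCC | intermediate
5 | 3-[3,4-bis(allyloxy)phenyl]pentanedioic acid | OC(=O)CC(CC(=O)O)c1ccc(OCC=C)c(OCC=C)c1 | intermediate
6 | 4-[3,4-bis(allyloxy)phenyl]oxane-2,6-dione | O=C1CC(c2ccc(OCC=C)c(OCC=C)c2)CC(=O)O1 | intermediate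
7 | (3S)-3-[3,4-bis(allyloxy)phenyl]-5-methoxy-5-oxopentanoic acid | COC(=O)C[C@@H](c1ccc(OCC=C)c(OCC=C)c1)CC(=O)O | intermediate
8 | (4S)-4-benzyl-1,3-oxazolidin-2-one | O=C1N[C@@H](Cc2ccccc2)CO1 | starting material
9 | pivalic mixed anhydride of 7 (not isolated) | COC(=O)C[C@@H](c1ccc(OCC=C)c(OCC=C)c1)CC(=O)OC(=O)C(C)(C)C | intermediate
10 | methyl (3S)-3-[3,4-bis(allyloxy)phenyl]-5-[(4S)-4-benzyl-2-oxo-1,3-oxazolidin-3-yl]-5-oxopentanoate | COC(=O)C[C@@H](c1ccc(OCC=C)c(OCC=C)c1)CC(=O)N1[C@@H](Cc2ccccc2)COC1=O | intermediate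
11 | 3,3-diethoxyprop-1-yne | C#CC(OCC)OCC | starting material
12 | lithium 3,3-diethoxyprop-1-yn-1-ide (not isolated) | [Li]C#CC(OCC)OCC | intermediate
13 | tert-butyl 4,4-diethoxybut-2-ynoate | CCOC(OCC)C#CC(=O)OC(C)(C)C | intermediate
14 | alkenylcopper adduct, vinyl cis to copper (not isolated) | C=C/C(C(OCC)OCC)=C(\[Cu])C(=O)OC(C)(C)C | intermediate
15 | tert-butyl (2Z)-3-(diethoxymethyl)penta-2,4-dienoate | C=C/C(C(OCC)OCC)=C/C(=O)OC(C)(C)C | intermediate
16 | 1,2,4-trioxolane (ozonide) of the vinyl group of 15 (not isolated) | CCOC(OCC)/C(=C\C(=O)OC(C)(C)C)C1OCOO1 | intermediate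
17 | tert-butyl (2Z)-3-(diethoxymethyl)-4-oxobut-2-enoate, formyl trans to the ester | O=C/C(C(OCC)OCC)=C/C(=O)OC(C)(C)C | intermediate
18 | dibutylboron (Z)-enolate of 10 (not isolated) | COC(=O)C[C@@H](c1ccc(OCC=C)c(OCC=C)c1)/C=C(\OB(CCCC)CCCC)N1[C@@H](Cc2ccccc2)COC1=O | intermediate
19 | dibutylboron aldolate of 20 (not isolated) | COC(=O)C[C@@H](c1ccc(OCC=C)c(OCC=C)c1)[C@H](C(=O)N1[C@@H](Cc2ccccc2)COC1=O)[C@@H](/C(C(OCC)OCC)=C/C(=O)OC(C)(C)C)OB(CCCC)CCCC | intermediate
20 | 1-tert-butyl 8-methyl (2Z,4S,5S,6R)-6-[3,4-bis(allyloxy)phenyl]-5-{[(4S)-4-benzyl-2-oxo-1,3-oxazolidin-3-yl]carbonyl}-3-(diethoxymethyl)-4-hydroxyoct-2-enedioate | COC(=O)C[C@@H](c1ccc(OCC=C)c(OCC=C)c1)[C@H](C(=O)N1[C@@H](Cc2ccccc2)COC1=O)[C@@H](/C(C(OCC)OCC)=C/C(=O)OC(C)(C)C)O | intermediate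
21 | hydroxy acid: 20 with the oxazolidinone replaced by OH, configuration unchanged (not isolated) | COC(=O)C[C@@H](c1ccc(OCC=C)c(OCC=C)c1)[C@H](C(=O)O)[C@@H](/C(C(OCC)OCC)=C/C(=O)OC(C)(C)C)O | intermediate
22 | (2S,3S,4R)-4-[3,4-bis(allyloxy)phenyl]-2-[(1Z)-3-tert-butoxy-1-(diethoxymethyl)-3-oxoprop-1-en-1-yl]-6-oxooxane-3-carboxylic acid, all substituents equatorial | O=C1C[C@@H](c2ccc(OCC=C)c(OCC=C)c2)[C@H](C(=O)O)[C@@H](/C(C(OCC)OCC)=C/C(=O)OC(C)(C)C)O1 | intermediate
23 | dipotassium carboxylate enolate of 22 (not isolated) | [K+].[K+].[O-]C1=C[C@@H](c2ccc(OCC=C)c(OCC=C)c2)[C@H](C(=O)[O-])[C@@H](/C(C(OCC)OCC)=C/C(=O)OC(C)(C)C)O1 | intermediate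
24 | trimethylsilyl ester O-trimethylsilyl ketene acetal of 22 (not isolated) | C[Si](C)(C)OC1=C[C@@H](c2ccc(OCC=C)c(OCC=C)c2)[C@H](C(=O)O[Si](C)(C)C)[C@@H](/C(C(OCC)OCC)=C/C(=O)OC(C)(C)C)O1 | intermediate
25 | bis(trimethylsilyl) ester of 26 (not isolated) | CCOC(OCC)C1=C[C@@H](C(=O)O[Si](C)(C)C)[C@H](c2ccc(OCC=C)c(OCC=C)c2)[C@@H](C(=O)O[Si](C)(C)C)[C@H]1C(=O)OC(C)(C)C | intermediate
26 | (3R,4S,5R,6R)-4-[3,4-bis(allyloxy)phenyl]-6-(tert-butoxycarbonyl)-1-(diethoxymethyl)cyclohex-1-ene-3,5-dicarboxylic acid (plan numbering) | CCOC(OCC)C1=C[C@@H](C(=O)O)[C@H](c2ccc(OCC=C)c(OCC=C)c2)[C@@H](C(=O)O)[C@H]1C(=O)OC(C)(C)C | intermediate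
27 | (3R,4S,5R,6R)-4-[3,4-bis(allyloxy)phenyl]-1-formylcyclohex-1-ene-3,5,6-tricarboxylic acid (plan numbering) | O=CC1=C[C@@H](C(=O)O)[C@H](c2ccc(OCC=C)c(OCC=C)c2)[C@@H](C(=O)O)[C@H]1C(=O)O | intermediate
28 | triallyl (3R,4S,5R,6R)-4-[3,4-bis(allyloxy)phenyl]-1-formylcyclohex-1-ene-3,5,6-tricarboxylate (plan numbering) | O=CC1=C[C@@H](C(=O)OCC=C)[C@H](c2ccc(OCC=C)c(OCC=C)c2)[C@@H](C(=O)OCC=C)[C@H]1C(=O)OCC=C | intermediate
29 | (R)-3-(3,4-dihydroxyphenyl)lactic acid (danshensu) | O[C@H](Cc1ccc(O)c(O)c1)C(=O)O | starting material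
30 | allyl (2R)-3-[3,4-bis(allyloxy)phenyl]-2-hydroxypropanoate | O[C@H](Cc1ccc(OCC=C)c(OCC=C)c1)C(=O)OCC=C | intermediate
31 | diethylphosphonoacetic acid | CCOP(=O)(CC(=O)O)OCC | starting material
32 | allyl (2R)-3-[3,4-bis(allyloxy)phenyl]-2-{[(diethoxyphosphoryl)acetyl]oxy}propanoate | CCOP(=O)(OCC)CC(=O)O[C@H](Cc1ccc(OCC=C)c(OCC=C)c1)C(=O)OCC=C | intermediate
33 | octaallyl derivative of the target | O=C(/C=C/C1=C[C@@H](C(=O)OCC=C)[C@H](c2ccc(OCC=C)c(OCC=C)c2)[C@@H](C(=O)OCC=C)[C@H]1C(=O)OCC=C)O[C@H](Cc1ccc(OCC=C)c(OCC=C)c1)C(=O)OCC=C | intermediate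
34 | CNP0327643.1, (2R)-2-{[(2E)-3-[(3R,4S,5R,6R)-3,5,6-tricarboxy-4-(3,4-dihydroxyphenyl)cyclohex-1-en-1-yl]prop-2-enoyl]oxy}-3-(3,4-dihydroxyphenyl)propanoic acid (plan numbering) | O=C(/C=C/C1=C[C@@H](C(=O)O)[C@H](c2ccc(O)c(O)c2)[C@@H](C(=O)O)[C@H]1C(=O)O)O[C@H](Cc1ccc(O)c(O)c1)C(=O)O | target

**Step count and risks**

Total step count: 17. Longest linear sequence: 12 steps (steps 1, 2, 3, 4, 5, 9, 10, 11, 12, 13, 16, 17).

Step 11. The dipotassium salt may aggregate and enolise incompletely, the labile trimethylsilyl ketene acetal may hydrolyse or be C-silylated before it rearranges, or the strained boat may be reached only at temperatures where the substrate decomposes. The fallback changes the substrate to a neutral triester with a sturdier silyl group instead of adjusting base or temperature. Setting out from 22, allyl bromide and KHCO3 in DMF give the allyl ester lactone F1. LiN(iPr)2 is added to F1 and tBuMe2SiCl in THF/HMPA at −78 °C (in situ trapping; the lactone methylene is more acidic and less hindered than the C3 methine) to give the tert-butyldimethylsilyl ketene acetal F2. Heating in toluene rearranges it to the silyl ester F3. Aqueous trifluoroacetic acid then removes silyl ester, tert-butyl ester and acetal together to give the diacid aldehyde F4, and allylation as in step 13 comes back to the route at 28.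

Step 9. The boron Lewis acid may ionise the acetal of 17, the doubly activated enal may oligomerise or react in a conjugate sense, and the β-aryl centre may erode facial selectivity. The fallback makes the C2–C3 bond by C-acylation and the carbinol centre by reduction. Because acylation and the boron aldol address opposite enolate faces, the enantiomeric auxiliary is used. Setting out from 7, the procedure of step 5 with (4R)-4-benzyl-1,3-oxazolidin-2-one gives the imide F5. Aldehyde 17 is oxidised (NaClO2, NaH2PO4, 2-methylbut-2-ene; Pinnick oxidation) to the acid F6 and converted with 1-chloro-N,N,2-trimethylprop-1-en-1-amine into the acid chloride F7. The lithium enolate of F5 (LiN(iPr)2, THF, −78 °C) is acylated by F7 on the face opposite the benzyl group to give the β-keto imide F8. Chelation-controlled reduction with Zn(BH4)2 gives the syn β-hydroxy imide F9, which differs from 20 only in the auxiliary. The conditions of step 10 then remove the auxiliary and close the lactone, coming back to the route at 22.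

Step 16. The amine base may remove the doubly activated C3 proton of 28 (α to an ester and γ to the enal) faster than the phosphonate anion adds, leading to epimerisation or migration of the C1=C2 double bond. The fallback is a base-free olefination with a stabilised ylide. Setting out from 30, bromoacetyl bromide and pyridine in CH2Cl2 give the bromoacetate F10, PPh3 in toluene gives the phosphonium bromide F11, and aqueous Na2CO3 gives the ylide F12. F12 and 28 in CH2Cl2 at room temperature (Wittig reaction of a stabilised ylide, E-selective) come back to the route at 33.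

**Further compounds**

F1 | step 11 | allyl ester of lactone acid 22 | O=C1C[C@@H](c2ccc(OCC=C)c(OCC=C)c2)[C@H](C(=O)OCC=C)[C@@H](/C(C(OCC)OCC)=C/C(=O)OC(C)(C)C)O1
F2 | step 11 | O-tert-butyldimethylsilyl ketene acetal of F1 | CC(C)(C)[Si](C)(C)OC1=C[C@@H](c2ccc(OCC=C)c(OCC=C)c2)[C@H](C(=O)OCC=C)[C@@H](/C(C(OCC)OCC)=C/C(=O)OC(C)(C)C)O1
F3 | step 11 | rearranged cyclohexene: C5 tert-butyldimethylsilyl ester, C3 allyl ester, C6 tert-butyl ester, C1 diethyl acetal | CCOC(OCC)C1=C[C@@H](C(=O)OCC=C)[C@H](c2ccc(OCC=C)c(OCC=C)c2)[C@@H](C(=O)O[Si](C)(C)C(C)(C)C)[C@H]1C(=O)OC(C)(C)C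
F4 | step 11 | C5,C6 diacid C3 allyl ester aldehyde | O=CC1=C[C@@H](C(=O)OCC=C)[C@H](c2ccc(OCC=C)c(OCC=C)c2)[C@@H](C(=O)O)[C@H]1C(=O)O
F5 | step 9 | methyl (3S)-3-[3,4-bis(allyloxy)phenyl]-5-[(4R)-4-benzyl-2-oxo-1,3-oxazolidin-3-yl]-5-oxopentanoate | COC(=O)C[C@@H](c1ccc(OCC=C)c(OCC=C)c1)CC(=O)N1[C@H](Cc2ccccc2)COC1=O
F6 | step 9 | 4-tert-butoxy-2-(diethoxymethyl)-4-oxobut-2-enoic acid, carboxyl trans to the ester | OC(=O)/C(C(OCC)OCC)=C/C(=O)OC(C)(C)C
F7 | step 9 | acid chloride of F6 | ClC(=O)/C(C(OCC)OCC)=C/C(=O)OC(C)(C)C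
F8 | step 9 | β-keto imide from F5 and F7 | COC(=O)C[C@@H](c1ccc(OCC=C)c(OCC=C)c1)[C@H](C(=O)N1[C@H](Cc2ccccc2)COC1=O)C(=O)/C(C(OCC)OCC)=C/C(=O)OC(C)(C)C
F9 | step 9 | syn β-hydroxy imide, (4R)-auxiliary analogue of 20 | COC(=O)C[C@@H](c1ccc(OCC=C)c(OCC=C)c1)[C@H](C(=O)N1[C@H](Cc2ccccc2)COC1=O)[C@@H](/C(C(OCC)OCC)=C/C(=O)OC(C)(C)C)O
F10 | step 16 | allyl (2R)-3-[3,4-bis(allyloxy)phenyl]-2-(bromoacetoxy)propanoate | BrCC(=O)O[C@H](Cc1ccc(OCC=C)c(OCC=C)c1)C(=O)OCC=C
F11 | step 16 | triphenylphosphonium bromide from F10 | [Br-].O=C(C[P+](c1ccccc1)(c1ccccc1)c1ccccc1)O[C@H](Cc1ccc(OCC=C)c(OCC=C)c1)C(=O)OCC=C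
F12 | step 16 | stabilised ylide from F11 | O=C(C=P(c1ccccc1)(c1ccccc1)c1ccccc1)O[C@H](Cc1ccc(OCC=C)c(OCC=C)c1)C(=O)OCC=C
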